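**Plan**

- Retrosynthesis: the two phenols are unmasked last (MOM acetals). Ring B (the pyranone) is cut at C4–C4a and, in the same operation, at O1–C8a. This leads back to an aryne of ring A (triple bond C4a≡C8a) and the alkoxide of an (S)-3-hydroxy Weinreb amide.
- Enabling feature: C4a and C8a are neighbouring carbons of the fully substituted ring A and must take up the C4 acyl carbon and O1. In the aryne the C5 oxygen sits beside C4a and the C8 methyl beside C8a, so the alkoxide should enter at C8a and leave the carbanion at C4a, six atoms from the amide carbonyl.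
- Forward, ring A: 2-methylresorcinol is MOM-protected, C-methylated and hydroxylated by two directed ortho-metalations, brominated, and converted by retro-Brook shift and triflation into the 2-silylaryl triflate.
- Forward, chain: stearoyl chloride and Meldrum's acid give the C20 β-keto ester; Noyori hydrogenation and amidation give the hydroxy Weinreb amide.
- Ring B is formed on ring A in the aryne annulation (O1–C8a first, then ring closure at C4–C4a); acid then removes the MOM groups.
- Stereochemistry: the only stereocentre, C2 (S), comes from the (S)-BINAP-controlled hydrogenation, and its C–O bond is never broken afterwards.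

Key step: step 9

Remark: 2-methylresorcinol, stearoyl chloride and Meldrum's acid are taken as commercial; C2 of the target is (S) (O1 > C3 > side chain > H), and the same spatial arrangement is (S) in every chain intermediate.

**Route**

Step 1
Reactants: 1 2-methylresorcinol (2-methylbenzene-1,3-diol)
Product: 2 1,3-bis(methoxymethoxy)-2-methylbenzene
Conditions: NaH (2.4 equiv), MOMCl (2.4 equiv), DMF, 0 °C → rt
Reagents that add atoms: chloromethyl methyl ether (MOMCl), COCCl
Why: Williamson-type O-alkylation of both phenoxides (MOM protection) should be clean, and the acetals later serve as ortho-directing groups and come off under mild acid.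

Step 2
Reactants: 2 1,3-bis(methoxymethoxy)-2-methylbenzene
Product: 4 1,3-bis(methoxymethoxy)-2,4-dimethylbenzene, via aryllithium 3 (not isolated)
Conditions: n-BuLi (1.2 equiv), TMEDA, THF, 0 °C; MeI, −78 °C → rt
Reagents that add atoms: iodomethane, CI
Why: Directed ortho-metalation by an OMOM group places lithium on the ring carbon next to it (the two such positions are equivalent), and the aryllithium is methylated by SN2 attack on MeI.

Step 3
Reactants: 4 1,3-bis(methoxymethoxy)-2,4-dimethylbenzene
Product: 7 2,4-bis(methoxymethoxy)-3,5-dimethylphenol, via aryllithium 5 (not isolated), via dimethyl arylboronate 6 (not isolated)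
Conditions: n-BuLi (1.2 equiv), TMEDA, THF, 0 °C; B(OMe)3, −78 °C → rt; 30% aq H2O2, 0 °C → rt
Reagents that add atoms: trimethyl borate, COB(OC)OC; hydrogen peroxide, OO
Why: A second directed ortho-metalation can only occur at the single ring C–H that is ortho to an OMOM group, and borylation followed by peroxide-induced 1,2-shift of the aryl group from boron to oxygen should give the phenol at the future C4a.

Step 4
Reactants: 7 2,4-bis(methoxymethoxy)-3,5-dimethylphenol
Product: 8 2-bromo-4,6-bis(methoxymethoxy)-3,5-dimethylphenol
Conditions: NBS (1.0 equiv), CH2Cl2, −78 → 0 °C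
Reagents that add atoms: N-bromosuccinimide, O=C1CCC(=O)N1Br
Why: Electrophilic aromatic bromination has only one free ring position, ortho to the phenol OH (the future C8a), and one equivalent at low temperature should avoid oxidation of the electron-rich ring.

Step 5
Reactants: 8 2-bromo-4,6-bis(methoxymethoxy)-3,5-dimethylphenol
Product: 11 4,6-bis(methoxymethoxy)-3,5-dimethyl-2-(trimethylsilyl)phenyl trifluoromethanesulfonate, via trimethylsilyl ether 9 (not isolated), via lithium phenoxide 10 (not isolated)
Conditions: HMDS, THF, 65 °C, then evaporation; n-BuLi (1.1 equiv), THF, −78 → −40 °C; Tf2O, −78 °C → rt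
Reagents that add atoms: hexamethyldisilazane, C[Si](C)(C)N[Si](C)(C)C; trifluoromethanesulfonic anhydride, O=S(=O)(OS(=O)(=O)C(F)(F)F)C(F)(F)F
Why: O-silylation, bromine–lithium exchange and 1,3-shift of silicon from oxygen to carbon (retro-Brook rearrangement) put SiMe3 on the ring, and triflation of the released phenoxide completes the standard entry to a 2-silylaryl triflate aryne precursor.

Step 6
Reactants: 12 stearoyl chloride (octadecanoyl chloride); 13 Meldrum's acid (2,2-dimethyl-1,3-dioxane-4,6-dione)
Product: 15 methyl 3-oxoicosanoate, via acyl Meldrum's acid 14 (not isolated)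
Conditions: pyridine (2 equiv), CH2Cl2, 0 °C → rt; then MeOH, reflux
Reagents that add atoms: methanol, CO
Why: C-acylation of Meldrum's acid followed by methanolysis with loss of acetone and CO2 (through the acylketene) is a standard β-keto ester synthesis.

Step 7
Reactants: 15 methyl 3-oxoicosanoate
Product: 16 methyl (3S)-3-hydroxyicosanoate
Conditions: H2 (10 bar), [RuCl(p-cymene)((S)-BINAP)]Cl (0.5 mol %), MeOH, 60 °C
Reagents that add atoms: none
Why: Noyori asymmetric hydrogenation of a β-keto ester delivers hydride to the ester-chelated ketone on the face fixed by (S)-BINAP, which should set the (S)-carbinol that becomes C2.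

Step 8
Reactants: 16 methyl (3S)-3-hydroxyicosanoate
Product: 17 (3S)-3-hydroxy-N-methoxy-N-methylicosanamide
Conditions: MeNH(OMe)·HCl (1.6 equiv), i-PrMgCl (4.2 equiv), THF, −20 → 0 °C
Reagents that add atoms: N,O-dimethylhydroxylamine hydrochloride, CNOC.Cl
Why: Aminolysis of the ester by the chloromagnesium amide of N,O-dimethylhydroxylamine (Weinreb amide formation) tolerates the free carbinol as its magnesium alkoxide and does not touch the stereocentre.

Step 9
Reactants: 17 (3S)-3-hydroxy-N-methoxy-N-methylicosanamide; 11 4,6-bis(methoxymethoxy)-3,5-dimethyl-2-(trimethylsilyl)phenyl trifluoromethanesulfonate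
Product: 22 (2S)-2-heptadecyl-5,7-bis(methoxymethoxy)-6,8-dimethylchroman-4-one, via sodium alkoxide 18 (not isolated), via aryne 19 (not isolated), via aryl anion 20 (not isolated), via hemiaminal alkoxide 21 (not isolated)
Conditions: NaH (1.05 equiv), THF, 0 °C; CsF (3 equiv), 18-crown-6 (3 equiv), slow addition of 11 (1.3 equiv), 0 °C → rt; sat. aq NH4Cl, 0 °C
Reagents that add atoms: none
Why: Proposed new method: fluoride strips SiMe3 from 11 and triflate leaves to give aryne 19 (C4a≡C8a of ring A), alkoxide 18 adds through oxygen at C8a (bond O1–C8a), and the C4a carbanion 20 then attacks the amide carbonyl to form C4–C4a, giving hemiaminal alkoxide 21, which releases ketone 22 only at the NH4Cl quench. The closest known reaction type is the fluoride-induced annulation of arynes with methyl salicylates to xanthones (phenoxide addition, then acylation of the aryl anion by the tethered ester), together with the Parham cyclisation of aryl anions onto tethered amides; an aliphatic β-alkoxy amide has not been shown in this role. Ring B closes in the 6-exo-trig mode by C–C bond formation at the amide carbonyl. No stereocentre is created that survives (C4 of 21 becomes the carbonyl carbon), and C2 should keep its (S) configuration because its C–O bond is not broken and the ketone is set free only at the quench, away from base that could open ring B by β-elimination. The step needs attack at C8a and not at C4a: the C5 OMOM oxygen, on the carbon next to C4a, polarises the triple bond by induction so that the nucleophile enters at the distal carbon C8a and the charge develops at C4a beside that oxygen, a bias expected to outweigh the steric effect of the C8 methyl group. Preforming the alkoxide (no O–H to quench 20), the six-atom tether and the low electrophilicity of the amide towards a second alkoxide should favour ring closure over protonation and oligomerisation.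

Step 10
Reactants: 22 (2S)-2-heptadecyl-5,7-bis(methoxymethoxy)-6,8-dimethylchroman-4-one
Product: 23 (2S)-2-heptadecyl-5,7-dihydroxy-6,8-dimethylchroman-4-one
Conditions: HCl (3 M in MeOH), THF, 40 °C
Reagents that add atoms: none
Why: Acid-catalysed acetal cleavage (MOM removal) should free both phenols, while the secondary alkyl aryl ether at C2 and the ketone are inert to dilute acid and the stereocentre takes no part.

**Compound list**

1 | 2-methylresorcinol (2-methylbenzene-1,3-diol) | Oc1cccc(O)c1C | starting material
2 | 1,3-bis(methoxymethoxy)-2-methylbenzene | COCOc1cccc(OCOC)c1C | intermediate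
3 | [2,4-bis(methoxymethoxy)-3-methylphenyl]lithium | COCOc1ccc([Li])c(OCOC)c1C | intermediate
4 | 1,3-bis(methoxymethoxy)-2,4-dimethylbenzene | COCOc1ccc(C)c(OCOC)c1C | intermediate
5 | [2,4-bis(methoxymethoxy)-3,5-dimethylphenyl]lithium | COCOc1c([Li])cc(C)c(OCOC)c1C | intermediate
6 | dimethyl [2,4-bis(methoxymethoxy)-3,5-dimethylphenyl]boronate | COCOc1c(B(OC)OC)cc(C)c(OCOC)c1C | intermediate
7 | 2,4-bis(methoxymethoxy)-3,5-dimethylphenol | COCOc1c(O)cc(C)c(OCOC)c1C | intermediate
8 | 2-bromo-4,6-bis(methoxymethoxy)-3,5-dimethylphenol | COCOc1c(O)c(Br)c(C)c(OCOC)c1C | intermediate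
9 | [2-bromo-4,6-bis(methoxymethoxy)-3,5-dimethylphenoxy]trimethylsilane | COCOc1c(O[Si](C)(C)C)c(Br)c(C)c(OCOC)c1C | intermediate
10 | lithium 4,6-bis(methoxymethoxy)-3,5-dimethyl-2-(trimethylsilyl)phenoxide | COCOc1c([O-])c([Si](C)(C)C)c(C)c(OCOC)c1C.[Li+] | intermediate
11 | 4,6-bis(methoxymethoxy)-3,5-dimethyl-2-(trimethylsilyl)phenyl trifluoromethanesulfonate | COCOc1c(OS(=O)(=O)C(F)(F)F)c([Si](C)(C)C)c(C)c(OCOC)c1C | intermediate
12 | stearoyl chloride (octadecanoyl chloride) | CCCCCCCCCCCCCCCCCC(=O)Cl | starting material
13 | Meldrum's acid (2,2-dimethyl-1,3-dioxane-4,6-dione) | CC1(C)OC(=O)CC(=O)O1 | starting material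
14 | 5-(1-hydroxyoctadecylidene)-2,2-dimethyl-1,3-dioxane-4,6-dione (acyl Meldrum's acid, enol form) | CCCCCCCCCCCCCCCCCC(O)=C1C(=O)OC(C)(C)OC1=O | intermediate
15 | methyl 3-oxoicosanoate | CCCCCCCCCCCCCCCCCC(=O)CC(=O)OC | intermediate
16 | methyl (3S)-3-hydroxyicosanoate | CCCCCCCCCCCCCCCCC[C@H](O)CC(=O)OC | intermediate
17 | (3S)-3-hydroxy-N-methoxy-N-methylicosanamide | CCCCCCCCCCCCCCCCC[C@H](O)CC(=O)N(C)OC | intermediate
18 | sodium (3S)-1-[methoxy(methyl)amino]-1-oxoicosan-3-olate | CCCCCCCCCCCCCCCCC[C@H]([O-])CC(=O)N(C)OC.[Na+] | intermediate
19 | 3,5-bis(methoxymethoxy)-4,6-dimethylbenzyne (1,2-didehydrobenzene; the OMOM-bearing C3 is the future C5) | COCOC1=C(C)C(OCOC)=C(C)C#C1 | intermediate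
20 | {2-[(3S)-1-[methoxy(methyl)amino]-1-oxoicosan-3-yl]oxy-4,6-bis(methoxymethoxy)-3,5-dimethylphenyl}sodium (C4a carbanion) | CCCCCCCCCCCCCCCCC[C@@H](CC(=O)N(C)OC)Oc1c([Na])c(OCOC)c(C)c(OCOC)c1C | intermediate
21 | sodium (2S)-2-heptadecyl-4-[methoxy(methyl)amino]-5,7-bis(methoxymethoxy)-6,8-dimethylchroman-4-olate | CCCCCCCCCCCCCCCCC[C@H]1CC([O-])(N(C)OC)c2c(OCOC)c(C)c(OCOC)c(C)c2O1.[Na+] | intermediate
22 | (2S)-2-heptadecyl-5,7-bis(methoxymethoxy)-6,8-dimethylchroman-4-one | CCCCCCCCCCCCCCCCC[C@H]1CC(=O)c2c(OCOC)c(C)c(OCOC)c(C)c2O1 | intermediate
23 | (2S)-2-heptadecyl-5,7-dihydroxy-6,8-dimethylchroman-4-one | CCCCCCCCCCCCCCCCC[C@H]1CC(=O)c2c(O)c(C)c(O)c(C)c2O1 | target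

**Step count and risks**

Total steps: 10. Longest linear sequence: 7 steps (steps 1–5, 9 and 10); the chain arm runs through steps 6–10 (5 steps).

Steps most likely to fail:

Step 9. The aryl anion may be protonated before it closes the ring (by traces of proton sources or by proton transfer from C3), or the alkoxide may be lost by silyl transfer from the precursor, so that only the open aryl ether forms or conversion stays low. The fallback makes the two bonds one after the other by known chemistry and sets out from 11 and hydroxy ester 16. CsF in MeCN at rt (addition of the neutral alcohol O–H across the aryne, same regiochemistry) should give methyl (3S)-3-[3,5-bis(methoxymethoxy)-2,4-dimethylphenoxy]icosanoate F1. LiOH in THF/H2O at 0 °C should then give (3S)-3-[3,5-bis(methoxymethoxy)-2,4-dimethylphenoxy]icosanoic acid F2. Intramolecular Friedel–Crafts acylation of F2 with trifluoroacetic anhydride in CH2Cl2 at 0 °C, at the only free ring position (ortho or para to all three oxygens), should close ring B and come back to the route at 22. An acetal lost at this stage is of no concern because step 10 removes both.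

Step 5. After bromine–lithium exchange the silyl shift to the crowded carbon between OSiMe3 and the methyl group may be slow, so that the aryllithium is protonated; the doubly flanked phenoxide may also triflate sluggishly. The fallback sets out from phenol 7 and replaces steps 4 and 5. Isopropyl isocyanate with catalytic Et3N in CH2Cl2 should give 2,4-bis(methoxymethoxy)-3,5-dimethylphenyl N-isopropylcarbamate F3. Carbamate-directed ortho-lithiation at the only ring C–H and C-silylation in one flask (TBSOTf, TMEDA; n-BuLi, TMEDA, −78 °C; TMSCl; acidic work-up) should give 4,6-bis(methoxymethoxy)-3,5-dimethyl-2-(trimethylsilyl)phenyl N-isopropylcarbamate F4. Cleavage of the carbamate with Et2NH and DBU in MeCN, followed by triflation of the phenoxide with PhNTf2, comes back at 11.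

Step 3. Ring metalation may be incomplete or may compete with deprotonation of a benzylic methyl group, and the very electron-rich phenol may be over-oxidised in the peroxide stage. The fallback sets out from 4. NBS in MeCN at 0 °C (electrophilic bromination at the carbon ortho and para to the two OMOM groups, the same carbon that step 3 lithiates) should give 1-bromo-2,4-bis(methoxymethoxy)-3,5-dimethylbenzene F5. Palladium-catalysed hydroxylation (Pd2(dba)3, t-BuXPhos, KOH, 1,4-dioxane/H2O, 100 °C) then comes back at 7.

**Further compounds**

F1 | step 9 | methyl (3S)-3-[3,5-bis(methoxymethoxy)-2,4-dimethylphenoxy]icosanoate | CCCCCCCCCCCCCCCCC[C@@H](CC(=O)OC)Oc1cc(OCOC)c(C)c(OCOC)c1C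
F2 | step 9 | (3S)-3-[3,5-bis(methoxymethoxy)-2,4-dimethylphenoxy]icosanoic acid | CCCCCCCCCCCCCCCCC[C@@H](CC(=O)O)Oc1cc(OCOC)c(C)c(OCOC)c1C
F3 | step 5 | 2,4-bis(methoxymethoxy)-3,5-dimethylphenyl N-isopropylcarbamate | CC(C)NC(=O)Oc1cc(C)c(OCOC)c(C)c1OCOC
F4 | step 5 | 4,6-bis(methoxymethoxy)-3,5-dimethyl-2-(trimethylsilyl)phenyl N-isopropylcarbamate | CC(C)NC(=O)Oc1c([Si](C)(C)C)c(C)c(OCOC)c(C)c1OCOC
F5 | step 3 | 1-bromo-2,4-bis(methoxymethoxy)-3,5-dimethylbenzene | COCOc1c(Br)cc(C)c(OCOC)c1C
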